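## Retrosynthetic overview
1. The E-styryl C=C is cut last. A Horner–Wadsworth–Emmons reaction joins aldehyde 24 (cyclohexene plus one coumarin, 23 heavy atoms) to coumarinylmethyl phosphonate 9 (22 heavy atoms).
2. Aldehyde 24 goes back to enone 18 and iodocoumarin 5. A reductive conjugate arylation places the aryl group anti to CH2OTIPS. The silyl enol ether it leaves fixes where the later C(CH3)=CH bond sits (triflate, then Negishi methylation).
3. Enone 18 comes from an enantioselective Diels–Alder reaction of Rawal diene 12 with methacrolein 13. This step sets the quaternary centre and forms the carbocycle.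
4. Both 5 and 9 come from resorcinol and ethyl propiolate by a Pechmann-type annulation.
5. Ring order: the coumarin pyranone ring (one batch, used twice) and the cyclohexene ring are made in parallel. No ring is formed after the couplings.

Assumption: (R,R)-1-naphthyl-TADDOL is taken to give the (S)-configured quaternary centre of 14. If the optical rotation of 17 shows the opposite sense, the (S,S)-catalyst is used and nothing else changes.

## Fragment A: iodocoumarin 5

Step 1
Reactants: 1 resorcinol
Product: 2 4-iodoresorcinol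
Conditions: ICl (1.0 equiv), Et2O, 0 °C to rt; aq. Na2SO3 wash
Reagents that add atoms: iodine monochloride, ClI
Why: Electrophilic aromatic iodination, in which ICl in ether attacks the position ortho to one hydroxyl and para to the other, leaving the crowded position between the two hydroxyls free.

Step 2
Reactants: 2 4-iodoresorcinol; 3 ethyl propiolate
Product: 4 7-hydroxy-6-iodo-2H-chromen-2-one
Conditions: ZnCl2 (1 equiv), dioxane, 100 °C, 2 h; then 1 M HCl
Reagents that add atoms: none
Why: Pechmann-type annulation, in which ZnCl2-promoted hydroarylation of the propiolate at the only open activated ring position (ortho to one OH, para to the other) followed by lactonisation gives the 6-iodo-7-hydroxy isomer only.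

Step 3
Reactants: 4 7-hydroxy-6-iodo-2H-chromen-2-one
Product: 5 6-iodo-7-methoxy-2H-chromen-2-one
Conditions: MeI, K2CO3, acetone, reflux
Reagents that add atoms: iodomethane, CI
Why: Williamson ether synthesis on the acidic 7-OH, under which the lactone and the aryl iodide are inert to carbonate in acetone.

## Fragment B: phosphonate 9

Step 4
Reactants: 5 6-iodo-7-methoxy-2H-chromen-2-one
Product: 6 7-methoxy-2-oxo-2H-chromene-6-carbaldehyde
Conditions: CO (1 atm), HCO2Na (1.5 equiv), PdCl2(PPh3)2 (3 mol %), DMF, 100 °C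
Reagents that add atoms: carbon monoxide, [C-]#[O+]
Why: Palladium-catalysed reductive carbonylation (formylation), in which oxidative addition of the aryl iodide, CO insertion and hydride transfer from formate give the aldehyde without touching the lactone.

Step 5
Reactants: 6 7-methoxy-2-oxo-2H-chromene-6-carbaldehyde
Product: 7 6-(hydroxymethyl)-7-methoxy-2H-chromen-2-one
Conditions: NaBH4, THF/MeOH, 0 °C, 20 min
Reagents that add atoms: none
Why: Chemoselective 1,2-reduction, since the aromatic aldehyde is reduced far faster at 0 °C than the conjugated lactone.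

Step 6
Reactants: 7 6-(hydroxymethyl)-7-methoxy-2H-chromen-2-one
Product: 8 6-(bromomethyl)-7-methoxy-2H-chromen-2-one
Conditions: PBr3 (0.4 equiv), CH2Cl2, 0 °C
Reagents that add atoms: phosphorus tribromide, BrP(Br)Br
Why: Activation of the benzylic alcohol as a phosphite ester followed by SN2 displacement by bromide.

Step 7
Reactants: 8 6-(bromomethyl)-7-methoxy-2H-chromen-2-one
Product: 9 diethyl [(7-methoxy-2-oxo-2H-chromen-6-yl)methyl]phosphonate
Conditions: P(OEt)3 (neat), 130 °C, EtBr distilled off
Reagents that add atoms: triethyl phosphite, CCOP(OCC)OCC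
Why: Michaelis–Arbuzov reaction of a reactive benzylic bromide under neutral conditions that leave the coumarin intact.

## Fragment C: chiral enone 18

Step 8
Reactants: 10 (E)-4-(dimethylamino)but-3-en-2-one
Product: 12 (E)-3-(tert-butyldimethylsilyloxy)-N,N-dimethylbuta-1,3-dien-1-amine (Rawal diene), via sodium dienolate 11 (not isolated)
Conditions: NaHMDS, THF, −78 °C; then TBSCl, −78 °C to rt; distillation
Reagents that add atoms: tert-butyldimethylsilyl chloride, CC(C)(C)[Si](C)(C)Cl
Why: Kinetic deprotonation of the methyl ketone of the vinylogous amide and O-silylation (silyl enol ether formation) give the E-configured 1-amino-3-siloxydiene.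

Step 9
Reactants: 12 Rawal diene; 13 methacrolein
Product: 15 [(1S,2R)-4-(tert-butyldimethylsilyloxy)-2-(dimethylamino)-1-methylcyclohex-3-en-1-yl]methanol, via Diels-Alder aldehyde 14 (not isolated)
Conditions: (R,R)-α,α,α′,α′-tetra(1-naphthyl)-TADDOL (20 mol %), toluene, −80 °C, 48 h; then LiAlH4, Et2O, −78 °C to rt
Reagents that add atoms: none
Why: In this hydrogen-bond-catalysed enantioselective Diels–Alder reaction the TADDOL hydroxyl activates the enal and a naphthyl group shields one of its faces, the nucleophilic CH2 terminus of the diene bonds to the enal CH2 so that the quaternary centre (S) forms next to nitrogen (endo, CHO cis to NMe2, about 90 % ee expected), and LiAlH4 then reduces the sensitive aldehyde in the same flask.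

Step 10
Reactants: 15 [(1S,2R)-4-(tert-butyldimethylsilyloxy)-2-(dimethylamino)-1-methylcyclohex-3-en-1-yl]methanol
Product: 17 (S)-4-(hydroxymethyl)-4-methylcyclohex-2-en-1-one, via beta-amino ketone 16 (not isolated)
Conditions: HF (48 % aq.) in MeCN, 0 °C to rt
Reagents that add atoms: none
Why: Desilylation of the silyl enol ether and E1cB β-elimination of dimethylamine unveil the enone, while the quaternary centre has no acidic hydrogen and cannot racemise.

Step 11
Reactants: 17 (S)-4-(hydroxymethyl)-4-methylcyclohex-2-en-1-one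
Product: 18 (S)-4-methyl-4-{[(triisopropylsilyl)oxy]methyl}cyclohex-2-en-1-one
Conditions: TIPSCl, imidazole, DMF, 40 °C
Reagents that add atoms: triisopropylsilyl chloride, CC(C)[Si](Cl)(C(C)C)C(C)C
Why: Silyl ether protection of the primary alcohol, where the bulky CH2OTIPS group is also the steric control element for the next step.

## Union of the fragments and endgame

Step 12
Reactants: 18 (S)-4-methyl-4-{[(triisopropylsilyl)oxy]methyl}cyclohex-2-en-1-one (1.3 equiv); 5 6-iodo-7-methoxy-2H-chromen-2-one
Product: 19 7-methoxy-6-[(1S,6S)-6-methyl-3-(triethylsilyloxy)-6-{[(triisopropylsilyl)oxy]methyl}cyclohex-2-en-1-yl]-2H-chromen-2-one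
Conditions: NiCl2(dme) (10 mol %, dme = 1,2-dimethoxyethane), neocuproine (10 mol %), Mn powder (2 equiv), Et3SiCl (1.5 equiv), DMF, 40 °C; filtration through Et3N-deactivated silica
Reagents that add atoms: chlorotriethylsilane, CC[Si](Cl)(CC)CC
Why: In this nickel-catalysed reductive conjugate arylation (cross-electrophile coupling) zerovalent nickel binds the enone on the face away from CH2OTIPS and passes the aryl group of 5 to the β-carbon on that face while Et3SiCl captures the oxygen, so the new CH–Ar centre (S) is trans to CH2OTIPS and cis to CH3, the enol ether is regiodefined, and no organometallic that could attack the coumarin is needed.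

Step 13
Reactants: 19 triethylsilyl enol ether
Product: 21 (3S,4S)-3-(7-methoxy-2-oxo-2H-chromen-6-yl)-4-methyl-4-{[(triisopropylsilyl)oxy]methyl}cyclohex-1-en-1-yl trifluoromethanesulfonate, via cesium enolate 20 (not isolated)
Conditions: CsF (2.5 equiv), PhNTf2 (1.5 equiv), DME, rt
Reagents that add atoms: N-phenylbis(trifluoromethanesulfonimide), O=S(=O)(N(c1ccccc1)S(=O)(=O)C(F)(F)F)C(F)(F)F
Why: Fluoride-triggered cleavage of the labile triethylsilyl enol ether and immediate O-triflation (enol triflate formation) keep the double-bond position, and the alkyl TIPS ether survives anhydrous CsF.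

Step 14
Reactants: 21 enol triflate
Product: 22 6-[(1S,6S)-3,6-dimethyl-6-{[(triisopropylsilyl)oxy]methyl}cyclohex-2-en-1-yl]-7-methoxy-2H-chromen-2-one
Conditions: MeZnCl (2 equiv), Pd(PPh3)4 (5 mol %), THF, 50 °C; minor diastereomer from step 12 removed by chromatography
Reagents that add atoms: methylzinc chloride, C[Zn]Cl
Why: Negishi cross-coupling at an unhindered alkenyl triflate, in which the methylzinc reagent does not add to the lactone or enoate and both stereocentres are untouched.

Step 15
Reactants: 22 TIPS ether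
Product: 23 6-[(1S,6S)-6-(hydroxymethyl)-3,6-dimethylcyclohex-2-en-1-yl]-7-methoxy-2H-chromen-2-one
Conditions: HF·pyridine, THF, 0 °C to rt; recrystallisation (EtOAc/heptane) to raise the ee
Reagents that add atoms: none
Why: Fluoride-mediated silyl ether cleavage under mildly acidic conditions that neither open the lactone nor move the trisubstituted alkene.

Step 16
Reactants: 23 primary alcohol
Product: 24 (1S,2R)-2-(7-methoxy-2-oxo-2H-chromen-6-yl)-1,4-dimethylcyclohex-3-ene-1-carbaldehyde
Conditions: Dess–Martin periodinane (1.3 equiv), CH2Cl2, rt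
Reagents that add atoms: none
Why: Dess–Martin oxidation of a neopentyl alcohol to an aldehyde that cannot enolise, so the geometry is unchanged (the 2R label follows only from a change of CIP priorities).

Step 17
Reactants: 24 aldehyde; 9 diethyl [(7-methoxy-2-oxo-2H-chromen-6-yl)methyl]phosphonate
Product: 26 7-methoxy-6-[(E)-2-[(1R,2S)-2-(7-methoxy-2-oxo-2H-chromen-6-yl)-1,4-dimethylcyclohex-3-en-1-yl]ethenyl]-2H-chromen-2-one (target), via sodiated phosphonate 25 (not isolated)
Conditions: 9 (1.3 equiv), NaH (1.25 equiv), THF, 0 °C, 30 min; then 24, 0 to 45 °C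
Reagents that add atoms: none
Why: Horner–Wadsworth–Emmons olefination with a benzylic phosphonate gives the E-alkene under thermodynamic control, reinforced by the quaternary neighbour, and the non-enolisable aldehyde keeps both stereocentres (the 1R label again follows only from priority rules).

## Compound list
1 | resorcinol | Oc1cccc(O)c1 | starting material
2 | 4-iodoresorcinol | Oc1ccc(I)c(O)c1 | intermediate
3 | ethyl propiolate | C#CC(=O)OCC | starting material
4 | 7-hydroxy-6-iodo-2H-chromen-2-one | Oc1cc2oc(=O)ccc2cc1I | intermediate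
5 | 6-iodo-7-methoxy-2H-chromen-2-one | COc1cc2oc(=O)ccc2cc1I | intermediate
6 | 7-methoxy-2-oxo-2H-chromene-6-carbaldehyde | COc1cc2oc(=O)ccc2cc1C=O | intermediate
7 | 6-(hydroxymethyl)-7-methoxy-2H-chromen-2-one | COc1cc2oc(=O)ccc2cc1CO | intermediate
8 | 6-(bromomethyl)-7-methoxy-2H-chromen-2-one | COc1cc2oc(=O)ccc2cc1CBr | intermediate
9 | diethyl [(7-methoxy-2-oxo-2H-chromen-6-yl)methyl]phosphonate | CCOP(=O)(Cc1cc2ccc(=O)oc2cc1OC)OCC | intermediate
10 | (E)-4-(dimethylamino)but-3-en-2-one | CC(=O)/C=C/N(C)C | starting material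
11 | sodium (E)-4-(dimethylamino)buta-1,3-dien-2-olate | [Na+].C=C([O-])/C=C/N(C)C | intermediate
12 | (E)-3-(tert-butyldimethylsilyloxy)-N,N-dimethylbuta-1,3-dien-1-amine | C=C(O[Si](C)(C)C(C)(C)C)/C=C/N(C)C | intermediate
13 | methacrolein | C=C(C)C=O | starting material
14 | (1S,2R)-4-(tert-butyldimethylsilyloxy)-2-(dimethylamino)-1-methylcyclohex-3-ene-1-carbaldehyde | O=C[C@@]1(C)CCC(O[Si](C)(C)C(C)(C)C)=C[C@H]1N(C)C | intermediate
15 | [(1S,2R)-4-(tert-butyldimethylsilyloxy)-2-(dimethylamino)-1-methylcyclohex-3-en-1-yl]methanol | OC[C@@]1(C)CCC(O[Si](C)(C)C(C)(C)C)=C[C@H]1N(C)C | intermediate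
16 | (3R,4S)-3-(dimethylamino)-4-(hydroxymethyl)-4-methylcyclohexan-1-one | OC[C@@]1(C)CCC(=O)C[C@H]1N(C)C | intermediate
17 | (S)-4-(hydroxymethyl)-4-methylcyclohex-2-en-1-one | OC[C@@]1(C)CCC(=O)C=C1 | intermediate
18 | (S)-4-methyl-4-{[(triisopropylsilyl)oxy]methyl}cyclohex-2-en-1-one | CC(C)[Si](C(C)C)(C(C)C)OC[C@@]1(C)CCC(=O)C=C1 | intermediate
19 | 7-methoxy-6-[(1S,6S)-6-methyl-3-(triethylsilyloxy)-6-{[(triisopropylsilyl)oxy]methyl}cyclohex-2-en-1-yl]-2H-chromen-2-one | CC(C)[Si](C(C)C)(C(C)C)OC[C@@]1(C)CCC(O[Si](CC)(CC)CC)=C[C@@H]1c1cc2ccc(=O)oc2cc1OC | intermediate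
20 | cesium (3S,4S)-3-(7-methoxy-2-oxo-2H-chromen-6-yl)-4-methyl-4-{[(triisopropylsilyl)oxy]methyl}cyclohex-1-en-1-olate | [Cs+].CC(C)[Si](C(C)C)(C(C)C)OC[C@@]1(C)CCC([O-])=C[C@@H]1c1cc2ccc(=O)oc2cc1OC | intermediate
21 | (3S,4S)-3-(7-methoxy-2-oxo-2H-chromen-6-yl)-4-methyl-4-{[(triisopropylsilyl)oxy]methyl}cyclohex-1-en-1-yl trifluoromethanesulfonate | CC(C)[Si](C(C)C)(C(C)C)OC[C@@]1(C)CCC(OS(=O)(=O)C(F)(F)F)=C[C@@H]1c1cc2ccc(=O)oc2cc1OC | intermediate
22 | 6-[(1S,6S)-3,6-dimethyl-6-{[(triisopropylsilyl)oxy]methyl}cyclohex-2-en-1-yl]-7-methoxy-2H-chromen-2-one | CC(C)[Si](C(C)C)(C(C)C)OC[C@@]1(C)CCC(C)=C[C@@H]1c1cc2ccc(=O)oc2cc1OC | intermediate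
23 | 6-[(1S,6S)-6-(hydroxymethyl)-3,6-dimethylcyclohex-2-en-1-yl]-7-methoxy-2H-chromen-2-one | OC[C@@]1(C)CCC(C)=C[C@@H]1c1cc2ccc(=O)oc2cc1OC | intermediate
24 | (1S,2R)-2-(7-methoxy-2-oxo-2H-chromen-6-yl)-1,4-dimethylcyclohex-3-ene-1-carbaldehyde | O=C[C@@]1(C)CCC(C)=C[C@@H]1c1cc2ccc(=O)oc2cc1OC | intermediate
25 | sodium salt of the carbanion of phosphonate 9 | [Na+].CCOP(=O)([CH-]c1cc2ccc(=O)oc2cc1OC)OCC | intermediate
26 | 7-methoxy-6-[(E)-2-[(1R,2S)-2-(7-methoxy-2-oxo-2H-chromen-6-yl)-1,4-dimethylcyclohex-3-en-1-yl]ethenyl]-2H-chromen-2-one | COc1cc2oc(=O)ccc2cc1/C=C/[C@@]1(C)CCC(C)=C[C@@H]1c1cc2ccc(=O)oc2cc1OC | target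

## Step count and weak points
- **Total step count:** 17.
- **Longest linear sequence:** 10 steps (8 to 17), which is 0.59 of the total.
- **Other branches:** steps 1–3 followed by 12–17 make 9 steps. Steps 1–7 followed by 17 make 8 steps.

**Step 12, reductive conjugate arylation next to a quaternary carbon with an ortho-methoxy aryl iodide.** The risks are low conversion, biaryl formation and modest facial selectivity. The fallback sets out from 5 and 18 and comes back at 21.
- Instead of coupling two electrophiles, 5 is first made into a nucleophile. Zinc insertion (Zn dust, LiCl, THF, 50 °C) gives (7-methoxy-2-oxo-2H-chromen-6-yl)zinc iodide F1, which tolerates the lactone.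
- F1 is added to 18 under rhodium catalysis ([RhCl(C2H4)2]2, (R)-BINAP, Me3SiCl, THF, rt).
- (R)-BINAP is the ligand enantiomer that attacks this same enone face in the parent cyclohexenone series. Catalyst and substrate control therefore reinforce each other.
- The product is the trimethylsilyl enol ether 7-methoxy-6-[(1S,6S)-6-methyl-3-(trimethylsilyloxy)-6-{[(triisopropylsilyl)oxy]methyl}cyclohex-2-en-1-yl]-2H-chromen-2-one F2.
- CsF/PhNTf2 then converts F2 into 21.

**Step 17, olefination of a very hindered aldehyde with a carbanion that can also add to coumarins.** The fallback sets out from 24 and 5 and comes back at 26.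
- The aldehyde is methylenated with a reagent that ignores lactones (Zn, CH2Br2, TiCl4, THF/CH2Cl2, 0 °C). This gives 6-[(1S,6R)-6-ethenyl-3,6-dimethylcyclohex-2-en-1-yl]-7-methoxy-2H-chromen-2-one F3.
- The terminal alkene of F3 has no allylic hydrogen, so it cannot isomerise.
- A Heck reaction with iodide 5 (Pd(OAc)2, P(o-tol)3, Et3N, DMF, 100 °C) then gives the E-styryl target 26 without any strong base.

**Step 9, enantiopurity and sense of induction of the cycloaddition.** The fallback sets out from 17 of insufficient ee and comes back at 17.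
- Classical resolution replaces reliance on the catalyst.
- Alcohol 17 is esterified with (1S,4R)-camphanic chloride (Et3N, DMAP, CH2Cl2). This gives [(S)-1-methyl-4-oxocyclohex-2-en-1-yl]methyl (1S,4R)-camphanate F4.
- F4 is crystallised to a single diastereomer, and its X-ray structure also proves the absolute configuration.
- Cleavage with K2CO3 in MeOH at 0 °C returns enantiopure 17.

## Further compounds
F1 | step 12 | (7-methoxy-2-oxo-2H-chromen-6-yl)zinc iodide | COc1cc2oc(=O)ccc2cc1[Zn]I
F2 | step 12 | 7-methoxy-6-[(1S,6S)-6-methyl-3-(trimethylsilyloxy)-6-{[(triisopropylsilyl)oxy]methyl}cyclohex-2-en-1-yl]-2H-chromen-2-one | CC(C)[Si](C(C)C)(C(C)C)OC[C@@]1(C)CCC(O[Si](C)(C)C)=C[C@@H]1c1cc2ccc(=O)oc2cc1OC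
F3 | step 17 | 6-[(1S,6R)-6-ethenyl-3,6-dimethylcyclohex-2-en-1-yl]-7-methoxy-2H-chromen-2-one | C=C[C@@]1(C)CCC(C)=C[C@@H]1c1cc2ccc(=O)oc2cc1OC
F4 | step 9 | [(S)-1-methyl-4-oxocyclohex-2-en-1-yl]methyl (1S,4R)-4,7,7-trimethyl-3-oxo-2-oxabicyclo[2.2.1]heptane-1-carboxylate | O=C(OC[C@@]1(C)CCC(=O)C=C1)[C@@]12CC[C@@](C)(C(=O)O1)C2(C)C
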